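Locants (labdane type): ring B = C5–C6–C7–C8–C9–C10, ring C = O–C8–C9–C11–C12–C13; C8, C10 and C13 carry CH3; C14–C15 = epoxide; acid arms C10–C1H2–C2O2H and C5–C4(CH3)2–C3O2H.
Cuts, in order: both CO2H (as 2-(trimethylsilyl)ethyl esters); epoxide O–C15 (from the 14,15-diol); ring C O–C13 together with ring B C8–C9 (open-chain keto alkene epoxy alcohol 22); C9=C11 (Wittig); the carvone ring bond C(=O)–CH2 that frees C9; C10–C1 (enolate alkylation); C5–C4 (Mukaiyama–Michael).
Forward: (S)-carvone takes the C4 unit, then the C1–C2 unit; ozonolysis cuts its ring (isopropenyl becomes the C8 methyl ketone, the ring CH2 leaves as formate); the C9 acid becomes the aldehyde and is joined to the C11–C15 chain; ring B, then ring C, close in one flask; the epoxide is re-formed at C14–C15 and the esters are removed.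
Enabling feature: the ring C oxygen bridges two fully substituted carbons, C8 (a former methyl ketone carbon, tied to C9 through C7–C6–C5–C10) and C13 (the 3-carbon of the 2,3-epoxy alcohol C13–C14–C15–OH); closing ring B by a C8 ketyl on C9 leaves the C8 oxygen 6-exo to C13.
Stereochemistry: the carvone stereocentre sets C5 and C10 (anti addition, anti alkylation) and is then erased; Sharpless epoxidation sets C13 and C14; the key step sets C8 and C9 in a chair and inverts C13.

Key step: step 14

Step 1
Reactants: 1 2-(trimethylsilyl)ethanol; 2 2-methylpropanoyl chloride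
Product: 3 2-(trimethylsilyl)ethyl 2-methylpropanoate
Conditions: pyridine, CH2Cl2, 0 °C to rt
Reagents that add atoms: none
Why: Esterification of a primary alcohol by an acyl chloride (nucleophilic acyl substitution); this ester is chosen because fluoride removes it at the end without touching an epoxide.

Step 2
Reactants: 3 2-(trimethylsilyl)ethyl 2-methylpropanoate
Product: 4 ketene silyl acetal of 3
Conditions: LiN(iPr)2, THF, −78 °C; Me3SiCl, −78 °C to rt
Reagents that add atoms: chlorotrimethylsilane, C[Si](C)(C)Cl
Why: Ester enolate formation and O-silylation should give the ketene silyl acetal, which has no geometry issue because the α-carbon carries two methyl groups.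

Step 3
Reactants: 5 (S)-(+)-carvone; 4 ketene silyl acetal of 3
Product: 6 silyl enol ether of the conjugate adduct (C3 side chain trans to the C5 isopropenyl group, carvone numbering)
Conditions: Me3SiNTf2 (5 mol %), CH2Cl2, −78 °C; Et3N quench
Reagents that add atoms: none
Why: Mukaiyama–Michael addition should form the C5–C4 bond by axial attack on the silylium-activated enone anti to the pseudo-equatorial isopropenyl group, and silyl transfer fixes the enol ether on the methyl-bearing carbon.

Step 4
Reactants: 7 bromoacetyl bromide; 1 2-(trimethylsilyl)ethanol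
Product: 8 2-(trimethylsilyl)ethyl bromoacetate
Conditions: pyridine, CH2Cl2, −20 to 0 °C
Reagents that add atoms: none
Why: Esterification by the acyl bromide (nucleophilic acyl substitution) is much faster than displacement of the alkyl bromide.

Step 5
Reactants: 6 silyl enol ether of the conjugate adduct; 8 2-(trimethylsilyl)ethyl bromoacetate
Product: 10 quaternary cyclohexanone (C2 acetate arm trans to the C3 side chain, C2 methyl cis to it), via lithium enolate 9 (not isolated)
Conditions: MeLi, THF, 0 °C; then 8, DMPU, −78 to 0 °C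
Reagents that add atoms: none
Why: MeLi cleaves the O–Si bond to the regiodefined lithium enolate, whose alkylation (enolate SN2 alkylation) should occur on the face anti to the bulky neighbouring side chain and so set the quaternary carbon C10.

Step 6
Reactants: 10 quaternary cyclohexanone
Product: 11 trimethylsilyl enol ether of 10 toward the ring CH2
Conditions: Me3SiOTf, Et3N, CH2Cl2, 0 °C
Reagents that add atoms: trimethylsilyl trifluoromethanesulfonate, C[Si](C)(C)OS(=O)(=O)C(F)(F)F
Why: Soft enolisation silylates the ketone at its only enolisable α-carbon and should leave both esters untouched.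

Step 7
Reactants: 11 trimethylsilyl enol ether of 10
Product: 13 keto acid (C9 acid, C8 methyl ketone), via formyl ketone acid 12 (not isolated)
Conditions: O3, CH2Cl2/MeOH, −78 °C; Me2S; then K2CO3, THF/H2O, rt; 1 M HCl work-up
Reagents that add atoms: ozone, [O-][O+]=O
Why: Ozonolysis should cut the silyl enol ether (to the C9 acid and a formyl group) and the isopropenyl group (to the methyl ketone), and retro-Claisen deformylation of the resulting 2-formyl ketone removes the former ring CH2 and erases the carvone stereocentre.

Step 8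
Reactants: 13 keto acid
Product: 14 S-ethyl thioester of 13
Conditions: (COCl)2, DMF (cat.), CH2Cl2, 0 °C; then EtSH, Et3N, 0 °C to rt
Reagents that add atoms: ethanethiol, CCS
Why: Acyl chloride formation and thiolysis (nucleophilic acyl substitution) should tolerate the hindered α-quaternary acid, the ketone and the esters.

Step 9
Reactants: 14 S-ethyl thioester of 13
Product: 15 keto aldehyde (C9 formyl)
Conditions: Et3SiH, Pd/C (10 %), acetone, rt
Reagents that add atoms: none
Why: Fukuyama reduction should convert the thioester into the aldehyde without reducing the ketone or the esters, and no alkene is present at this stage.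

Step 10
Reactants: 16 4-bromobut-1-yne
Product: 18 (2E)-5-bromo-3-methylpent-2-en-1-ol, via alkenylalane 17 (not isolated)
Conditions: Me3Al, Cp2ZrCl2 (25 mol %), CH2Cl2, 0 °C to rt; then (CH2O)n, rt; 1 M HCl work-up
Reagents that add atoms: trimethylaluminium, C[Al](C)C; formaldehyde (as paraformaldehyde), C=O
Why: Negishi carboalumination adds CH3 and Al syn with methyl on the internal carbon, and hydroxymethylation of the alkenylalane with retention should give the (E)-trisubstituted allylic alcohol.

Step 11
Reactants: 18 (2E)-5-bromo-3-methylpent-2-en-1-ol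
Product: 19 [(3E)-5-hydroxy-3-methylpent-3-en-1-yl]triphenylphosphonium bromide
Conditions: PPh3, MeCN, reflux
Reagents that add atoms: triphenylphosphine, c1ccc(cc1)P(c1ccccc1)c1ccccc1
Why: SN2 quaternisation of the primary bromide should proceed without touching the allylic alcohol or the alkene geometry.

Step 12
Reactants: 15 keto aldehyde; 19 phosphonium bromide
Product: 21 (9Z,13E)-dienol keto diester, via phosphonium ylide 20 (not isolated)
Conditions: NaN(SiMe3)2 (2.1 equiv on 19), THF, −78 to 0 °C; then 15, −78 °C to rt; H2O work-up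
Reagents that add atoms: none
Why: Wittig olefination with the non-stabilised ylide should take the aldehyde in preference to the ketone and give mainly the (Z)-alkene, whose geometry is of no consequence because C9 and C11 both become sp3 in step 14.

Step 13
Reactants: 21 (9Z,13E)-dienol keto diester
Product: 22 (13S,14S)-epoxy alcohol
Conditions: Ti(OiPr)4 (10 mol %), L-(+)-diethyl tartrate (12 mol %), t-BuOOH, 4 Å molecular sieves, CH2Cl2, −20 °C
Reagents that add atoms: tert-butyl hydroperoxide, CC(C)(C)OO
Why: Sharpless asymmetric epoxidation epoxidises only the allylic alcohol alkene, and L-(+)-tartrate should give the (13S,14S) epoxide as it does for geraniol-type (E)-allylic alcohols.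

Step 14
Reactants: 22 (13S,14S)-epoxy alcohol
Product: 24 ring B/ring C 14,15-diol, via epoxy cyclohexanol 23 (not isolated)
Conditions: SmI2 (4 equiv), HMPA, t-BuOH (2 equiv), THF, −78 °C to rt; then camphorsulfonic acid, 0 °C to rt, same flask
Reagents that add atoms: none
Why: Proposed new method: SmI2/HMPA reduces the C8 methyl ketone to a samarium ketyl whose carbon adds 6-exo-trig to C9 of the C9=C11 alkene (ring B); the C11 radical is reduced and protonated by t-BuOH, and the C8 oxygen, freed from trivalent samarium by camphorsulfonic acid, opens the protonated 2,3-epoxy alcohol at its fully substituted carbon C13 in a 6-exo-tet, SN2-like attack (ring C), leaving the C14 and C15 hydroxyls. The closest known reaction types are the samarium diiodide ketyl–olefin cyclisation of unactivated olefinic ketones and the acid-mediated 6-exo opening of trisubstituted epoxides by tertiary alcohols; running them as one operation on an epoxy alcohol is the untested part. C8 and C9 are set in the only chair that keeps the C5 and C10 side arms equatorial: the bulky O–Sm group sits equatorial and anti to the alkene, so the C8 methyl is axial and cis to the C10 methyl, and C11 is equatorial, so O and C11 come out trans-diequatorial as ring C needs. C13 is set by inversion of the (13S) centre made in step 13, and C14 is not touched. The step needs radical closure faster than simple ketone reduction (HMPA, the poor hydrogen donor t-BuOH), 6-exo over 7-endo radical attack, and attack at C13 over C14 (six- over seven-membered ring, cation-stabilising tertiary carbon); the esters are neither reducible nor in reach.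

Step 15
Reactants: 24 ring B/ring C 14,15-diol
Product: 26 bis[2-(trimethylsilyl)ethyl] ester of the target, via primary tosylate 25 (not isolated)
Conditions: NaH, 1-(p-toluenesulfonyl)imidazole, THF, 0 °C to rt; H2O work-up
Reagents that add atoms: none
Why: Selective sulfonylation of the primary alkoxide followed by intramolecular Williamson displacement by the neighbouring secondary alkoxide should close the terminal epoxide with retention at C14.

Step 16
Reactants: 26 bis[2-(trimethylsilyl)ethyl] ester of the target
Product: 27 CNP0160287.2 (target diacid; 5S,8S,9S,10R,13R,14S in the locants above)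
Conditions: Bu4NF, THF, rt; NaH2PO4 work-up (pH 4–5)
Reagents that add atoms: none
Why: Fluoride-induced β-elimination of both 2-(trimethylsilyl)ethyl esters should free the two acids, including the hindered C3 acid, under conditions an epoxide tolerates.

Compound list
1 | 2-(trimethylsilyl)ethanol | C[Si](C)(C)CCO | starting material
2 | 2-methylpropanoyl chloride | CC(C)C(=O)Cl | starting material
3 | 2-(trimethylsilyl)ethyl 2-methylpropanoate | CC(C)C(=O)OCC[Si](C)(C)C | intermediate
4 | trimethyl({2-methyl-1-[2-(trimethylsilyl)ethoxy]prop-1-en-1-yl}oxy)silane (ketene silyl acetal) | CC(C)=C(O[Si](C)(C)C)OCC[Si](C)(C)C | intermediate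
5 | (S)-(+)-carvone | CC1=CC[C@@H](CC1=O)C(C)=C | starting material
6 | silyl enol ether of the conjugate adduct; carvone numbering: 2-methyl-1-(trimethylsilyloxy)cyclohex-1-ene with C(CH3)2CO2CH2CH2SiMe3 at C3 trans to isopropenyl at C5 | CC1=C(O[Si](C)(C)C)C[C@@H](C(C)=C)C[C@@H]1C(C)(C)C(=O)OCC[Si](C)(C)C | intermediate
7 | bromoacetyl bromide | BrCC(=O)Br | starting material
8 | 2-(trimethylsilyl)ethyl bromoacetate | BrCC(=O)OCC[Si](C)(C)C | intermediate
9 | lithium enolate corresponding to 6 (O–Li in place of O–SiMe3) | CC1=C(O[Li])C[C@@H](C(C)=C)C[C@@H]1C(C)(C)C(=O)OCC[Si](C)(C)C | intermediate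
10 | quaternary cyclohexanone; carvone numbering: 2-methyl-2-(CH2CO2CH2CH2SiMe3)-3-[C(CH3)2CO2CH2CH2SiMe3]-5-isopropenylcyclohexanone, C3 group trans to the C5 isopropenyl and to the C2 acetate arm | O=C1C[C@@H](C(C)=C)C[C@H](C(C)(C)C(=O)OCC[Si](C)(C)C)[C@@]1(C)CC(=O)OCC[Si](C)(C)C | intermediate
11 | trimethylsilyl enol ether of 10 (C1=C6, carvone numbering) | C[Si](C)(C)OC1=C[C@@H](C(C)=C)C[C@H](C(C)(C)C(=O)OCC[Si](C)(C)C)[C@@]1(C)CC(=O)OCC[Si](C)(C)C | intermediate
12 | formyl ketone acid: 13 with a formyl group on C7 (configuration there as formed, labile) | OC(=O)[C@](C)(CC(=O)OCC[Si](C)(C)C)[C@@H](C(C)(C)C(=O)OCC[Si](C)(C)C)C[C@@H](C=O)C(C)=O | intermediate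
13 | keto acid HO2C(C9)–C10(CH3)(CH2CO2R)–C5H[C(CH3)2CO2R]–C6H2–C7H2–C8(=O)CH3, R = CH2CH2SiMe3; C5 and C10 as in 27 | OC(=O)[C@](C)(CC(=O)OCC[Si](C)(C)C)[C@@H](C(C)(C)C(=O)OCC[Si](C)(C)C)CCC(C)=O | intermediate
14 | S-ethyl thioester of 13 | CCSC(=O)[C@](C)(CC(=O)OCC[Si](C)(C)C)[C@@H](C(C)(C)C(=O)OCC[Si](C)(C)C)CCC(C)=O | intermediate
15 | keto aldehyde (C9 formyl in place of the C9 acid of 13) | O=C[C@](C)(CC(=O)OCC[Si](C)(C)C)[C@@H](C(C)(C)C(=O)OCC[Si](C)(C)C)CCC(C)=O | intermediate
16 | 4-bromobut-1-yne | C#CCCBr | starting material
17 | [(1E)-4-bromo-2-methylbut-1-en-1-yl]dimethylalane | C[Al](C)/C=C(C)/CCBr | intermediate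
18 | (2E)-5-bromo-3-methylpent-2-en-1-ol | OC/C=C(C)/CCBr | intermediate
19 | [(3E)-5-hydroxy-3-methylpent-3-en-1-yl]triphenylphosphonium bromide | OC/C=C(C)/CC[P+](c1ccccc1)(c1ccccc1)c1ccccc1.[Br-] | intermediate
20 | phosphonium ylide of 19 as its sodium alkoxide | [Na+].[O-]C/C=C(C)/CC=P(c1ccccc1)(c1ccccc1)c1ccccc1 | intermediate
21 | (9Z,13E)-dienol keto diester: 15 with CH=O replaced by C9H=C11H–C12H2–C13(CH3)=C14H–C15H2OH | CC(=O)CC[C@H](C(C)(C)C(=O)OCC[Si](C)(C)C)[C@@](C)(CC(=O)OCC[Si](C)(C)C)/C=C\C/C(C)=C/CO | intermediate
22 | (13S,14S)-13,14-epoxide of 21 (2,3-epoxy alcohol) | CC(=O)CC[C@H](C(C)(C)C(=O)OCC[Si](C)(C)C)[C@@](C)(CC(=O)OCC[Si](C)(C)C)/C=C\C[C@]1(C)O[C@H]1CO | intermediate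
23 | epoxy cyclohexanol: ring B closed (C8 OH equatorial, C8 CH3 axial, C9 H axial), side chain on C9 still the (13S,14S)-epoxy alcohol | C[C@]1(O)CC[C@H](C(C)(C)C(=O)OCC[Si](C)(C)C)[C@@](C)(CC(=O)OCC[Si](C)(C)C)[C@@H]1CC[C@]2(C)O[C@H]2CO | intermediate
24 | ring B/ring C diol: 26 with (14S)-CH(OH)–CH2OH on C13 in place of the epoxide | C[Si](C)(C)CCOC(=O)C(C)(C)[C@H]1CC[C@]2(C)O[C@@](C)([C@@H](O)CO)CC[C@H]2[C@]1(C)CC(=O)OCC[Si](C)(C)C | intermediate
25 | C15 p-toluenesulfonate of 24 | C[Si](C)(C)CCOC(=O)C(C)(C)[C@H]1CC[C@]2(C)O[C@@](C)([C@@H](O)COS(=O)(=O)c3ccc(C)cc3)CC[C@H]2[C@]1(C)CC(=O)OCC[Si](C)(C)C | intermediate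
26 | bis[2-(trimethylsilyl)ethyl] ester of 27 | C[Si](C)(C)CCOC(=O)C(C)(C)[C@H]1CC[C@]2(C)O[C@@](C)([C@@H]3CO3)CC[C@H]2[C@]1(C)CC(=O)OCC[Si](C)(C)C | intermediate
27 | CNP0160287.2 | CC(C)(C(=O)O)[C@H]1CC[C@]2(C)O[C@@](C)([C@@H]3CO3)CC[C@H]2[C@]1(C)CC(=O)O | target

Total steps: 16. Longest linear sequence: 13 steps (1, 2, 3, 5, 6, 7, 8, 9, 12, 13, 14, 15, 16).

Steps most likely to fail

Step 14. The 2,3-epoxy alcohol may be consumed before the C8 alkoxide exists (iodide opening promoted by trivalent samarium, epoxide migration at the samarium alkoxide, or reductive deoxygenation), or the alkoxide may fail to reach C13 in the strongly coordinating medium. The fallback separates the two bond formations into known reactions and brings in the epoxide only after the C–C bond is made. It sets out from 21 and comes back at 24. Compound 21 is cyclised alone with SmI2/HMPA/t-BuOH (ketyl–olefin cyclisation) to the ring B tertiary alcohol that keeps the (E)-allylic alcohol side chain F1. Sharpless epoxidation of F1 (Ti(OiPr)4, L-(+)-diethyl tartrate, t-BuOOH) then gives 23 as an isolated compound, and catalytic camphorsulfonic acid in CH2Cl2 closes ring C to 24.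

Step 5. C-alkylation of the tetrasubstituted enolate beside the very bulky C3 side chain may lose to O-alkylation or to proton transfer from the acidic bromoacetate. The fallback brings in the two-carbon arm as an allyl group and reveals the ester later through an anhydride. It sets out from 9 and comes back at 13. Enolate 9 is allylated with allyl bromide to the C-allyl ketone F2, and soft enolisation (Me3SiOTf, Et3N) gives the silyl enol ether F3. Ozonolysis (Me2S), then NaClO2/NaH2PO4/2-methylbut-2-ene, oxidises all three cleaved positions; the β-keto acid on the former ring CH loses CO2, giving the keto succinic acid F4. Ac2O closes the cyclic anhydride F5, which 2-(trimethylsilyl)ethanol 1 with DMAP should open at its less hindered carbonyl to give 13.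

Step 12. Enolisation of the methyl ketone by the basic ylide, followed by intramolecular aldol closure onto the hindered formyl group, may outrun olefination. The fallback masks the ketone before the aldehyde is made. It sets out from 14 and comes back at 21. Thioester 14 is ketalised (ethane-1,2-diol, TsOH cat., benzene, reflux) to the dioxolane thioester F6, Fukuyama reduction (Et3SiH, Pd/C) gives the dioxolane aldehyde F7, and Wittig reaction with ylide 20 gives the dioxolane dienol F8. Pyridinium p-toluenesulfonate in wet acetone then frees the ketone to give 21.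

Further compounds
F1 | step 14 | ring B tertiary alcohol with the (13E)-allylic alcohol side chain (23 without the epoxide oxygen) | C[C@]1(O)CC[C@H](C(C)(C)C(=O)OCC[Si](C)(C)C)[C@@](C)(CC(=O)OCC[Si](C)(C)C)[C@@H]1CC/C(C)=C/CO
F2 | step 5 | C-allyl ketone (10 with allyl in place of the acetate arm) | O=C1C[C@@H](C(C)=C)C[C@H](C(C)(C)C(=O)OCC[Si](C)(C)C)[C@@]1(C)CC=C
F3 | step 5 | trimethylsilyl enol ether of F2 | C[Si](C)(C)OC1=C[C@@H](C(C)=C)C[C@H](C(C)(C)C(=O)OCC[Si](C)(C)C)[C@@]1(C)CC=C
F4 | step 5 | keto succinic acid (13 with CH2CO2H in place of the ester arm) | OC(=O)[C@](C)(CC(=O)O)[C@@H](C(C)(C)C(=O)OCC[Si](C)(C)C)CCC(C)=O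
F5 | step 5 | cyclic anhydride of F4 | O=C1OC(=O)C[C@]1(C)[C@@H](C(C)(C)C(=O)OCC[Si](C)(C)C)CCC(C)=O
F6 | step 12 | dioxolane thioester (14 with the C8 ketone as its ethylene ketal) | CCSC(=O)[C@](C)(CC(=O)OCC[Si](C)(C)C)[C@@H](C(C)(C)C(=O)OCC[Si](C)(C)C)CCC1(C)OCCO1
F7 | step 12 | dioxolane aldehyde (15 with the C8 ketone as its ethylene ketal) | O=C[C@](C)(CC(=O)OCC[Si](C)(C)C)[C@@H](C(C)(C)C(=O)OCC[Si](C)(C)C)CCC1(C)OCCO1
F8 | step 12 | dioxolane dienol (21 with the C8 ketone as its ethylene ketal) | CC1(CC[C@H](C(C)(C)C(=O)OCC[Si](C)(C)C)[C@@](C)(CC(=O)OCC[Si](C)(C)C)/C=C\C/C(C)=C/CO)OCCO1
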